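**Strategy.** The 26-membered lactone (C1 carbonyl, ring numbered to the oxygen-bearing C25, side chain C1'–C6') is cut at the C9 carbinol, which lies between the C8 and C10 methylenes and the oxygenated C7 and C11. One acyl-anion carbon therefore joins two terminal epoxides: lithiated 2-silyl-1,3-dithiane opens the C3–C8 epoxide at C8, a solvent-triggered 1,4-Brook shift silylates O7 and renews the anion, which opens the L-arabinose-derived C10–C15 epoxide at C10. The precursors are a syn-5,7 epoxide carrying only TBS ethers and an acetonide-protected TIPS-alkynyl epoxide. Directed reduction, an anti-aldol at C3, esterification and Stille closure of the pentaene finish the macrolide.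

Key step: step 13

Remark (numbering): chain intermediates are named with the target numbering (C1–C26, C26 being the methyl on C25; side chain C1'–C6'); their configurations are fixed by the SMILES in the compound list.
Remark (precursor design): the west epoxide carries C3 as the TBS ether of the primary alcohol and O5 as a TBS ether, because an aldehyde acetal at C3 would not survive the later acidic removal of the 12,13-acetonide, and because any O5/O7 silyl exchange during the relay is then degenerate. All hydroxyls are later carried as silyl ethers, so the last step needs only buffered fluoride.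
Remark (supply): the six starting materials (3-(tert-butyldimethylsilyloxy)propanal, L-arabinose, 2-(tert-butyldimethylsilyl)-1,3-dithiane, methyl 3-oxooctanoate, 3,4-di-O-acetyl-L-fucal and (E)-1,2-bis(tributylstannyl)ethene) and all reagents, including (−)-Ipc2B(allyl) solution, are taken as commercial.

**West epoxide (C3–C8)**

Step 1
Reactants: 1 3-(tert-butyldimethylsilyloxy)propanal
Product: 3 (S)-1-(tert-butyldimethylsilyloxy)hex-5-en-3-ol, via borinate ester 2 (not isolated)
Conditions: (−)-Ipc2B(allyl) (1 M in pentane), Et2O, −78 °C; then 3 M NaOH, 30% H2O2, 0 °C → rt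
Reagents that add atoms: (−)-B-allyldiisopinocampheylborane, C=CCB([C@@H]1C[C@@H]2C[C@H]([C@H]1C)C2(C)C)[C@@H]1C[C@@H]2C[C@H]([C@H]1C)C2(C)C
Why: Brown asymmetric allylboration proceeds through a chair-like closed transition state in which the isopinocampheyl groups derived from (+)-α-pinene direct the allyl group to the aldehyde face that should give the (S)-carbinol, which sets C5.

Step 2
Reactants: 3 (S)-1-(tert-butyldimethylsilyloxy)hex-5-en-3-ol
Product: 4 tert-butyl (S)-1-(tert-butyldimethylsilyloxy)hex-5-en-3-yl carbonate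
Conditions: Boc2O, DMAP (0.2 equiv), MeCN, rt
Reagents that add atoms: di-tert-butyl dicarbonate, CC(C)(C)OC(=O)OC(=O)OC(C)(C)C
Why: DMAP-catalysed carbonate formation on the secondary alcohol installs the internal oxygen nucleophile for the halocyclisation without touching the alkene or the silyl ether.

Step 3
Reactants: 4 tert-butyl (S)-1-(tert-butyldimethylsilyloxy)hex-5-en-3-yl carbonate
Product: 5 (4R,6R)-4-(iodomethyl)-6-[2-(tert-butyldimethylsilyloxy)ethyl]-1,3-dioxan-2-one
Conditions: IBr, PhMe, −85 °C; aq. Na2S2O3/NaHCO3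
Reagents that add atoms: iodine monobromide, BrI
Why: Iodocarbonate cyclisation (6-exo attack of the carbonate carbonyl on the iodonium ion, then loss of the tert-butyl group) should favour the cis-4,6-disubstituted carbonate through a chair with both substituents equatorial, which sets C7 syn to O5.

Step 4
Reactants: 5 (4R,6R)-4-(iodomethyl)-6-[2-(tert-butyldimethylsilyloxy)ethyl]-1,3-dioxan-2-one
Product: 6 (2R)-4-(tert-butyldimethylsilyloxy)-1-[(2R)-oxiran-2-yl]butan-2-ol
Conditions: K2CO3, MeOH, rt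
Reagents that add atoms: none
Why: Methanolysis of the cyclic carbonate followed by intramolecular Williamson closure of the C7 alkoxide on the primary iodide should give the terminal epoxide with C5 and C7 unchanged.

Step 5
Reactants: 6 (2R)-4-(tert-butyldimethylsilyloxy)-1-[(2R)-oxiran-2-yl]butan-2-ol
Product: 7 west epoxide (R)-2-[(R)-2,4-bis(tert-butyldimethylsilyloxy)butyl]oxirane
Conditions: TBSCl, imidazole, DMF, rt
Reagents that add atoms: tert-butyldimethylsilyl chloride, CC(C)(C)[Si](C)(C)Cl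
Why: Imidazole-promoted silylation of the secondary alcohol is a standard protection that leaves the epoxide intact.

**East epoxide (C10–C15)**

Step 6
Reactants: 8 L-arabinose
Product: 9 L-arabinose diethyl dithioacetal
Conditions: EtSH, conc. HCl, 0 °C
Reagents that add atoms: ethanethiol, CCS
Why: Acid-catalysed dithioacetalisation opens the pyranose to the acyclic form, the classical entry to aldehydo sugars.

Step 7
Reactants: 9 L-arabinose diethyl dithioacetal
Product: 10 2,3:4,5-di-O-isopropylidene-L-arabinose diethyl dithioacetal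
Conditions: 2,2-dimethoxypropane, acetone, CSA (cat.), rt
Reagents that add atoms: 2,2-dimethoxypropane, COC(C)(C)OC
Why: Acid-catalysed transketalisation of the acyclic tetraol should give the known pairing of a trans-2,3-dioxolane and a terminal 4,5-dioxolane.

Step 8
Reactants: 10 2,3:4,5-di-O-isopropylidene-L-arabinose diethyl dithioacetal
Product: 11 2,3:4,5-di-O-isopropylidene-aldehydo-L-arabinose
Conditions: I2, NaHCO3, acetone/H2O, 0 °C → rt
Reagents that add atoms: water, O
Why: Iodine-mediated oxidative hydrolysis of the dithioacetal under bicarbonate buffering releases the aldehyde without acid, so the acetonides and the α-stereocentre should survive.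

Step 9
Reactants: 11 2,3:4,5-di-O-isopropylidene-aldehydo-L-arabinose
Product: 12 1,2-dideoxy-3,4:5,6-di-O-isopropylidene-L-arabino-hex-1-ynitol
Conditions: dimethyl (1-diazo-2-oxopropyl)phosphonate, K2CO3, MeOH, 0 °C → rt
Reagents that add atoms: dimethyl (1-diazo-2-oxopropyl)phosphonate, COP(=O)(OC)C(=[N+]=[N-])C(C)=O
Why: Seyferth–Gilbert homologation with the Ohira–Bestmann reagent converts the aldehyde into the terminal alkyne under mild carbonate conditions that acetonide-protected α-alkoxy aldehydes normally tolerate.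

Step 10
Reactants: 12 1,2-dideoxy-3,4:5,6-di-O-isopropylidene-L-arabino-hex-1-ynitol
Product: 14 1,2-dideoxy-3,4:5,6-di-O-isopropylidene-1-(triisopropylsilyl)-L-arabino-hex-1-ynitol, via lithium acetylide 13 (not isolated)
Conditions: n-BuLi, THF, −78 °C; TIPSCl, −78 °C → rt
Reagents that add atoms: triisopropylsilyl chloride, CC(C)[Si](Cl)(C(C)C)C(C)C
Why: Deprotonation and C-silylation of the terminal alkyne removes the acidic hydrogen that would quench the dithiane anion, and the bulky silyl group resists alkoxides.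

Step 11
Reactants: 14 1,2-dideoxy-3,4:5,6-di-O-isopropylidene-1-(triisopropylsilyl)-L-arabino-hex-1-ynitol
Product: 15 1,2-dideoxy-3,4-O-isopropylidene-1-(triisopropylsilyl)-L-arabino-hex-1-ynitol
Conditions: AcOH/H2O (7:3), 40 °C
Reagents that add atoms: none
Why: Regioselective acetal hydrolysis should remove the terminal dioxolane faster than the internal trans-disubstituted one, the usual order in acyclic sugar diacetonides.

Step 12
Reactants: 15 1,2-dideoxy-3,4-O-isopropylidene-1-(triisopropylsilyl)-L-arabino-hex-1-ynitol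
Product: 17 east epoxide 5,6-anhydro-1,2-dideoxy-3,4-O-isopropylidene-1-(triisopropylsilyl)-L-arabino-hex-1-ynitol, via primary tosylate 16 (not isolated)
Conditions: NaH, N-tosylimidazole, THF, 0 °C → rt
Reagents that add atoms: none
Why: One-pot sulfonylation and Williamson closure, in which the primary alkoxide is tosylated selectively and the neighbouring secondary alkoxide displaces the sulfonate, keeps the configuration of C11.

**Key coupling**

Step 13
Reactants: 18 2-(tert-butyldimethylsilyl)-1,3-dithiane; 7 west epoxide; 17 east epoxide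
Product: 22 C3–C15 dithiane (O3/O5/O7 TBS; O11 free; 12,13-acetonide; TIPS alkyne), via lithiated silyl dithiane 19 (not isolated), via lithium alkoxide 20 (not isolated), via relay dithiane anion 21 (not isolated)
Conditions: t-BuLi, Et2O, −78 → −45 °C; 7, Et2O, −78 → −25 °C; then 17, HMPA, THF, −78 °C → rt; aq. NH4Cl
Reagents that add atoms: none
Why: Deprotonation of 18 gives anion 19, which opens 7 by SN2 attack at the unsubstituted C8 in ether, where alkoxide 20 is stable; HMPA added with the second epoxide triggers a 1,4-Brook rearrangement (silicon from C9 to O7) that regenerates a dithiane anion 21, and this opens 17 at C10. The closest known reaction type is the multicomponent linchpin coupling of a 2-silyl-1,3-dithiane with two different epoxides (anion relay chemistry). No ring of the target is closed and no stereocentre is created, since C5 and C7 come from 7 and C11–C13 from 17 and none of them is touched. The step needs the two epoxides to enter in a fixed order and each at its CH2 carbon; the order is secured by the solvent gate (no Brook shift before HMPA) and the regiochemistry by both epoxides being monosubstituted. The TIPS group removes the acidic alkyne hydrogen, the acetonide excludes O12-to-O11 silyl migration, and silyl exchange between O5 and O7 is degenerate because both end as TBS ethers. The product has O7 silylated and O11 free, which is the differentiation that the directed reduction of the C9 ketone requires.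

**Polyol elaboration to the C3 aldehyde**

Step 14
Reactants: 22 C3–C15 dithiane
Product: 23 C9 ketone (11-hydroxy-9-oxo; other groups as in 22)
Conditions: MeI, CaCO3, MeCN/H2O (9:1), 45 °C
Reagents that add atoms: water, O
Why: Alkylative dithiane hydrolysis (S-methylation, then hydrolysis of the sulfonium ion) under carbonate buffering unmasks the ketone without acid or heavy-metal salts, so silyl ethers, acetonide and silylalkyne should survive.

Step 15
Reactants: 23 C9 ketone
Product: 24 9,11-anti diol (other groups as in 22)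
Conditions: Me4NBH(OAc)3, MeCN/AcOH (1:1), −30 °C
Reagents that add atoms: none
Why: Evans–Saksena reduction binds boron to the free O11 hydroxyl and delivers hydride intramolecularly through a chair transition state, which should set C9 anti to O11 and therefore syn to the silylated O7.

Step 16
Reactants: 24 9,11-anti diol
Product: 26 (3S,4S,5S,7R,9R,11R)-tridec-1-yne-3,4,5,7,9,11,13-heptol, via acetonide pentaol 25 (not isolated)
Conditions: TBAF, THF, 0 °C → rt; then 2 M HCl, MeOH, rt
Reagents that add atoms: none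
Why: Fluoride cleaves the three silyl ethers and the C-silyl alkyne, and acid-catalysed acetal hydrolysis then removes the acetonide while the alkyne terminus is still a robust propargylic triol, so no acid-labile group remains to be removed once the pentaene exists.

Step 17
Reactants: 26 (3S,4S,5S,7R,9R,11R)-tridec-1-yne-3,4,5,7,9,11,13-heptol
Product: 27 (3S,4S,5S,7R,9R,11R)-13-(triethylsilyloxy)tridec-1-yne-3,4,5,7,9,11-hexol
Conditions: TESCl (1.1 equiv), pyridine, −30 → 0 °C
Reagents that add atoms: chlorotriethylsilane, CC[Si](Cl)(CC)CC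
Why: Silyl chlorides in pyridine at low temperature react much faster with an unhindered primary hydroxyl than with secondary ones (selective silyl ether formation), so the C3 oxygen should be silylated first, and any over-silylated material converges in step 18 because that step puts the same group on every remaining hydroxyl.

Step 18
Reactants: 27 (3S,4S,5S,7R,9R,11R)-13-(triethylsilyloxy)tridec-1-yne-3,4,5,7,9,11-hexol
Product: 28 heptakis(triethylsilyl) ether of 26
Conditions: TESOTf (9 equiv), 2,6-lutidine, CH2Cl2, −40 → 0 °C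
Reagents that add atoms: triethylsilyl trifluoromethanesulfonate, CC[Si](CC)(CC)OS(=O)(=O)C(F)(F)F
Why: Triflate-mediated silylation with a hindered pyridine base is forceful enough to cover all six secondary hydroxyls, including the crowded contiguous C11–C13 triol, while the terminal alkyne C–H and the primary silyl ether are untouched.

Step 19
Reactants: 28 heptakis(triethylsilyl) ether
Product: 30 (E)-vinyl iodide (C14 methyl; C15 iodide; O3–O13 TES), via alkenylalane 29 (not isolated)
Conditions: AlMe3, Cp2ZrCl2 (0.5 equiv), (CH2Cl)2, rt; then I2, THF, −30 → 0 °C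
Reagents that add atoms: trimethylaluminium, C[Al](C)C; iodine, II
Why: Negishi zirconium-catalysed carboalumination adds methyl and aluminium syn across the terminal alkyne with methyl on the internal carbon C14, and iodinolysis of the alkenylalane with retention should give the (E)-trisubstituted vinyl iodide.

Step 20
Reactants: 30 (E)-vinyl iodide
Product: 32 C3 aldehyde (O5–O13 TES; C15 iodide), via alkoxysulfonium salt 31 (not isolated)
Conditions: (COCl)2, DMSO, CH2Cl2, −78 → −40 °C; Et3N, −78 → 0 °C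
Reagents that add atoms: none
Why: Under Swern conditions activated DMSO attacks the unhindered primary triethylsilyl ether oxygen and converts it directly into the aldehyde while secondary triethylsilyl ethers are retained, a known one-pot selective deprotection–oxidation.

**Side-chain donor**

Step 21
Reactants: 33 methyl 3-oxooctanoate
Product: 34 methyl (S)-3-hydroxyoctanoate
Conditions: H2 (50 atm), RuCl2[(S)-BINAP] (0.5 mol %), MeOH, 50 °C
Reagents that add atoms: none
Why: Noyori asymmetric hydrogenation of a β-keto ester with the (S)-BINAP ruthenium catalyst should deliver hydrogen to the ketone face that gives the (S)-alcohol, which sets C1'.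

Step 22
Reactants: 34 methyl (S)-3-hydroxyoctanoate
Product: 35 (S)-3-hydroxyoctanoic acid
Conditions: LiOH, THF/H2O, rt; then aq. HCl
Reagents that add atoms: lithium hydroxide, [Li+].[OH-]
Why: Ester saponification frees the acid needed for acylal formation without affecting the carbinol centre.

Step 23
Reactants: 35 (S)-3-hydroxyoctanoic acid
Product: 36 (2S,6S)-2-tert-butyl-6-pentyl-1,3-dioxan-4-one
Conditions: pivalaldehyde, TsOH·H2O (cat.), CH2Cl2, reflux, water separator
Reagents that add atoms: pivalaldehyde, CC(C)(C)C=O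
Why: Acid-catalysed acetalisation of the β-hydroxy acid under water removal gives the 1,3-dioxan-4-one, whose cis isomer with both substituents equatorial is thermodynamically favoured and is purified by crystallisation or chromatography.

**Anti-aldol triad and C1 acid**

Step 24
Reactants: 36 (2S,6S)-2-tert-butyl-6-pentyl-1,3-dioxan-4-one; 32 C3 aldehyde
Product: 38 aldol adduct (dioxanone on C1/O1'; free 3-OH), via lithium enolate 37 (not isolated)
Conditions: LiN(iPr)2, THF, −78 °C; then 32, −78 °C; AcOH, −78 °C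
Reagents that add atoms: none
Why: In this aldol addition of a 1,3-dioxan-4-one lithium enolate the ring fixes the E(O) enolate geometry and the aldehyde adds to the face trans to the pentyl group, so a chair Zimmerman–Traxler transition state should give the 2,1'-anti and 2,3-anti relationships of the target at C2 and C3.

Step 25
Reactants: 38 aldol adduct
Product: 39 dihydroxy acid (free 1'-OH and 3-OH; C1 acid)
Conditions: LiOH·H2O, THF/H2O (3:1), 0 °C → rt; 0.1 M HCl to pH 4, 0 °C
Reagents that add atoms: lithium hydroxide, [Li+].[OH-]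
Why: Saponification of the acylal, in which hydroxide adds to the lactone carbonyl and the expelled hemiacetal alkoxide collapses to pivalaldehyde, releases the C1 acid and the C1' hydroxyl without enolising C2.

Step 26
Reactants: 39 dihydroxy acid
Product: 41 bis-TES acid (O1' and O3 TES; C1 acid), via silyl ester 40 (not isolated)
Conditions: TESOTf, 2,6-lutidine, CH2Cl2, −78 → 0 °C; then aq. NaHCO3, MeOH, rt; pH 5 buffer
Reagents that add atoms: triethylsilyl trifluoromethanesulfonate, CC[Si](CC)(CC)OS(=O)(=O)C(F)(F)F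
Why: Triflate-mediated silylation covers both hydroxyls and the acid, and the labile silyl ester is hydrolysed selectively in mildly basic aqueous methanol to leave the bis-silyl ether acid.

**Polyene alcohol (C16–C26)**

Step 27
Reactants: 42 3,4-di-O-acetyl-L-fucal
Product: 43 (2E,4S,5S)-4-acetoxy-5-hydroxyhex-2-enal
Conditions: HgSO4 (cat.), 5 mM H2SO4, 1,4-dioxane/H2O, rt
Reagents that add atoms: water, O
Why: Perlin hydrolysis of the glycal (mercury-catalysed hydration at C1–C2, ring opening and loss of the C3 acetate) gives the (E)-enal with the C4 acetate and the former ring oxygen as a free hydroxyl, so C24 and C25 come unchanged from L-fucose.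

Step 28
Reactants: 43 (2E,4S,5S)-4-acetoxy-5-hydroxyhex-2-enal
Product: 44 (2E,4S,5S)-4-acetoxy-5-(triethylsilyloxy)hex-2-enal
Conditions: TESCl, imidazole, CH2Cl2, 0 °C
Reagents that add atoms: chlorotriethylsilane, CC[Si](Cl)(CC)CC
Why: Silylation of the free secondary alcohol blocks acetyl migration and gives a temporary group that can later be removed in the presence of a TBS ether.

Step 29
Reactants: 44 (2E,4S,5S)-4-acetoxy-5-(triethylsilyloxy)hex-2-enal
Product: 45 (2E,4E,6S,7S)-6-acetoxy-7-(triethylsilyloxy)octa-2,4-dienal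
Conditions: Ph3P=CHCHO, PhMe, 70 °C
Reagents that add atoms: (triphenylphosphoranylidene)acetaldehyde, O=CC=P(c1ccccc1)(c1ccccc1)c1ccccc1
Why: Wittig two-carbon homologation with the stabilised formylmethylene ylide should form the new double bond with E geometry.

Step 30
Reactants: 45 (2E,4E,6S,7S)-6-acetoxy-7-(triethylsilyloxy)octa-2,4-dienal
Product: 46 (2S,3S,4E,6E,8E)-9-iodo-2-(triethylsilyloxy)nona-4,6,8-trien-3-yl acetate
Conditions: CrCl2, CHI3, THF, 0 °C → rt, dark
Reagents that add atoms: iodoform, IC(I)I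
Why: In the Takai olefination the geminal dichromium species from iodoform adds to the aldehyde and eliminates to the (E)-vinyl iodide, and ester and silyl ether are inert to CrCl2.

Step 31
Reactants: 46 trienyl iodide acetate
Product: 47 (2S,3S,4E,6E,8E)-9-iodo-2-(triethylsilyloxy)nona-4,6,8-trien-3-ol
Conditions: DIBAL-H, CH2Cl2, −78 °C; aq. potassium sodium tartrate
Reagents that add atoms: none
Why: Reductive cleavage of the acetate by the aluminium hydride at low temperature avoids free alkoxide and hence silyl migration, and leaves the trienyl iodide untouched.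

Step 32
Reactants: 47 (2S,3S,4E,6E,8E)-9-iodo-2-(triethylsilyloxy)nona-4,6,8-trien-3-ol
Product: 48 (2S,3S,4E,6E,8E)-3-(tert-butyldimethylsilyloxy)-9-iodo-2-(triethylsilyloxy)nona-4,6,8-triene
Conditions: TBSOTf, 2,6-lutidine, CH2Cl2, −78 °C
Reagents that add atoms: tert-butyldimethylsilyl trifluoromethanesulfonate, CC(C)(C)[Si](C)(C)OS(=O)(=O)C(F)(F)F
Why: Triflate-mediated silylation of the allylic secondary alcohol under hindered-base buffering installs the O24 group that lasts to the final fluoride step.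

Step 33
Reactants: 48 bis-silyl trienyl iodide
Product: 49 (2S,3S,4E,6E,8E)-3-(tert-butyldimethylsilyloxy)-9-iodonona-4,6,8-trien-2-ol
Conditions: HF·pyridine, pyridine, THF, 0 °C
Reagents that add atoms: none
Why: Buffered fluoride should cleave the secondary triethylsilyl ether much faster than the secondary tert-butyldimethylsilyl ether, a standard selective desilylation that involves no carbocation at the allylic centre.

Step 34
Reactants: 49 (2S,3S,4E,6E,8E)-3-(tert-butyldimethylsilyloxy)-9-iodonona-4,6,8-trien-2-ol; 50 (E)-1,2-bis(tributylstannyl)ethene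
Product: 51 (2S,3S,4E,6E,8E,10E)-3-(tert-butyldimethylsilyloxy)-11-(tributylstannyl)undeca-4,6,8,10-tetraen-2-ol
Conditions: 50 (4 equiv), PdCl2(MeCN)2 (5 mol %), iPr2NEt, DMF/THF, rt, dark
Reagents that add atoms: none
Why: Stille coupling of the alkenyl iodide with an excess of the distannylethene transfers one stannylvinyl unit with retention of both alkene geometries, and the excess should suppress double coupling.

**Union, ring closure and deprotection**

Step 35
Reactants: 41 bis-TES acid; 51 stannyl tetraenol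
Product: 53 seco ester (C1–O25 ester; C15 iodide; C16 stannane), via mixed anhydride 52 (not isolated)
Conditions: 2,4,6-Cl3C6H2COCl, Et3N, PhMe, rt; then 51, DMAP, PhMe, rt
Reagents that add atoms: none
Why: In the Yamaguchi esterification DMAP attacks the mixed trichlorobenzoic anhydride at the aliphatic carbonyl and the resulting acylpyridinium acylates the C25 hydroxyl, conditions that vinylstannanes and silyl ethers tolerate.

Step 36
Reactants: 53 seco ester
Product: 54 nonasilyl macrolide (O1'/O3/O5/O7/O9/O11/O12/O13 TES; O24 TBS)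
Conditions: Pd2(dba)3, AsPh3, iPr2NEt, DMF/THF (1 mM), rt, dark
Reagents that add atoms: none
Why: Intramolecular Stille coupling with triphenylarsine as a transmetalation-accelerating ligand joins C15 to C16 with retention of both alkene geometries, and high dilution favours closure of the 26-membered ring.

Step 37
Reactants: 54 nonasilyl macrolide
Product: 55 target macrolide CNP0296784.1
Conditions: HF·pyridine, pyridine, THF, 0 °C → rt
Reagents that add atoms: none
Why: Buffered fluoride desilylation removes all nine silyl ethers without the acid or base that could ionise the allylic C13 and C24 carbinols, open the lactone or start a retro-aldol.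

**Compound list**

1 | 3-(tert-butyldimethylsilyloxy)propanal | O=CCCO[Si](C)(C)C(C)(C)C | starting material
2 | diisopinocampheylborinate of (S)-1-(tert-butyldimethylsilyloxy)hex-5-en-3-ol | C=CC[C@@H](CCO[Si](C)(C)C(C)(C)C)OB([C@@H]1C[C@@H]2C[C@H]([C@H]1C)C2(C)C)[C@@H]1C[C@@H]2C[C@H]([C@H]1C)C2(C)C | intermediate (not isolated)
3 | (S)-1-(tert-butyldimethylsilyloxy)hex-5-en-3-ol | C=CC[C@H](O)CCO[Si](C)(C)C(C)(C)C | intermediate
4 | tert-butyl (S)-1-(tert-butyldimethylsilyloxy)hex-5-en-3-yl carbonate | C=CC[C@H](OC(=O)OC(C)(C)C)CCO[Si](C)(C)C(C)(C)C | intermediate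
5 | (4R,6R)-4-(iodomethyl)-6-[2-(tert-butyldimethylsilyloxy)ethyl]-1,3-dioxan-2-one (cis) | IC[C@H]1C[C@@H](CCO[Si](C)(C)C(C)(C)C)OC(=O)O1 | intermediate
6 | (2R)-4-(tert-butyldimethylsilyloxy)-1-[(2R)-oxiran-2-yl]butan-2-ol | C1O[C@@H]1C[C@H](O)CCO[Si](C)(C)C(C)(C)C | intermediate
7 | west epoxide, (R)-2-[(R)-2,4-bis(tert-butyldimethylsilyloxy)butyl]oxirane (C3–C8; 5,7-syn) | C1O[C@@H]1C[C@H](O[Si](C)(C)C(C)(C)C)CCO[Si](C)(C)C(C)(C)C | intermediate
8 | L-arabinose | O=C[C@H](O)[C@@H](O)[C@@H](O)CO | starting material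
9 | L-arabinose diethyl dithioacetal | CCSC(SCC)[C@H](O)[C@@H](O)[C@@H](O)CO | intermediate
10 | 2,3:4,5-di-O-isopropylidene-L-arabinose diethyl dithioacetal | CCSC(SCC)[C@H](O1)[C@@H](OC1(C)C)[C@@H](O2)COC2(C)C | intermediate
11 | 2,3:4,5-di-O-isopropylidene-aldehydo-L-arabinose | O=C[C@H](O1)[C@@H](OC1(C)C)[C@@H](O2)COC2(C)C | intermediate
12 | 1,2-dideoxy-3,4:5,6-di-O-isopropylidene-L-arabino-hex-1-ynitol | C#C[C@H](O1)[C@@H](OC1(C)C)[C@@H](O2)COC2(C)C | intermediate
13 | lithium acetylide of 12 | [Li]C#C[C@H](O1)[C@@H](OC1(C)C)[C@@H](O2)COC2(C)C | intermediate (not isolated)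
14 | 1,2-dideoxy-3,4:5,6-di-O-isopropylidene-1-(triisopropylsilyl)-L-arabino-hex-1-ynitol | CC(C)[Si](C(C)C)(C(C)C)C#C[C@H](O1)[C@@H](OC1(C)C)[C@@H](O2)COC2(C)C | intermediate
15 | 1,2-dideoxy-3,4-O-isopropylidene-1-(triisopropylsilyl)-L-arabino-hex-1-ynitol (5,6-diol) | CC(C)[Si](C(C)C)(C(C)C)C#C[C@H](O1)[C@@H](OC1(C)C)[C@@H](O)CO | intermediate
16 | 6-O-tosyl derivative of 15 | CC(C)[Si](C(C)C)(C(C)C)C#C[C@H](O1)[C@@H](OC1(C)C)[C@@H](O)COS(=O)(=O)c1ccc(C)cc1 | intermediate (not isolated)
17 | east epoxide, 5,6-anhydro-1,2-dideoxy-3,4-O-isopropylidene-1-(triisopropylsilyl)-L-arabino-hex-1-ynitol (C10–C15) | CC(C)[Si](C(C)C)(C(C)C)C#C[C@H](O1)[C@@H](OC1(C)C)[C@@H](O2)C2 | intermediate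
18 | 2-(tert-butyldimethylsilyl)-1,3-dithiane | C[Si](C)(C(C)(C)C)C1SCCCS1 | starting material
19 | 2-lithio-2-(tert-butyldimethylsilyl)-1,3-dithiane | [Li]C1([Si](C)(C)C(C)(C)C)SCCCS1 | intermediate (not isolated)
20 | lithium O7-alkoxide of the C8-alkylated 2-silyl dithiane | [Li]O[C@@H](CC1([Si](C)(C)C(C)(C)C)SCCCS1)C[C@H](O[Si](C)(C)C(C)(C)C)CCO[Si](C)(C)C(C)(C)C | intermediate (not isolated)
21 | C9-lithio dithiane after Brook shift (O7 TBS) | [Li]C1(C[C@H](O[Si](C)(C)C(C)(C)C)C[C@H](O[Si](C)(C)C(C)(C)C)CCO[Si](C)(C)C(C)(C)C)SCCCS1 | intermediate (not isolated)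
22 | C3–C15 dithiane: 3,5,7-tris(TBS-oxy), 9,9-(propane-1,3-diyldithio), 11-hydroxy, 12,13-O-isopropylidene, 15-TIPS alkyne | CC(C)[Si](C(C)C)(C(C)C)C#C[C@H](O1)[C@@H](OC1(C)C)[C@@H](O)CC2(SCCCS2)C[C@H](O[Si](C)(C)C(C)(C)C)C[C@H](O[Si](C)(C)C(C)(C)C)CCO[Si](C)(C)C(C)(C)C | intermediate
23 | C9 ketone (11-hydroxy-9-oxo analogue of 22) | CC(C)[Si](C(C)C)(C(C)C)C#C[C@H](O1)[C@@H](OC1(C)C)[C@@H](O)CC(=O)C[C@H](O[Si](C)(C)C(C)(C)C)C[C@H](O[Si](C)(C)C(C)(C)C)CCO[Si](C)(C)C(C)(C)C | intermediate
24 | 9,11-anti diol (7,9-syn) | CC(C)[Si](C(C)C)(C(C)C)C#C[C@H](O1)[C@@H](OC1(C)C)[C@@H](O)C[C@H](O)C[C@H](O[Si](C)(C)C(C)(C)C)C[C@H](O[Si](C)(C)C(C)(C)C)CCO[Si](C)(C)C(C)(C)C | intermediate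
25 | 12,13-O-isopropylidene pentaol with terminal alkyne | C#C[C@H](O1)[C@@H](OC1(C)C)[C@@H](O)C[C@H](O)C[C@H](O)C[C@H](O)CCO | intermediate (not isolated)
26 | (3S,4S,5S,7R,9R,11R)-tridec-1-yne-3,4,5,7,9,11,13-heptol | C#C[C@H](O)[C@@H](O)[C@@H](O)C[C@H](O)C[C@H](O)C[C@H](O)CCO | intermediate
27 | (3S,4S,5S,7R,9R,11R)-13-(triethylsilyloxy)tridec-1-yne-3,4,5,7,9,11-hexol (primary mono-TES ether of 26) | C#C[C@H](O)[C@@H](O)[C@@H](O)C[C@H](O)C[C@H](O)C[C@H](O)CCO[Si](CC)(CC)CC | intermediate
28 | heptakis(triethylsilyl) ether of 26 | C#C[C@H](O[Si](CC)(CC)CC)[C@@H](O[Si](CC)(CC)CC)[C@@H](O[Si](CC)(CC)CC)C[C@H](O[Si](CC)(CC)CC)C[C@H](O[Si](CC)(CC)CC)C[C@H](O[Si](CC)(CC)CC)CCO[Si](CC)(CC)CC | intermediate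
29 | (E)-C15 dimethylalanyl C14-methyl alkene | C[Al](C)/C=C(\C)[C@H](O[Si](CC)(CC)CC)[C@@H](O[Si](CC)(CC)CC)[C@@H](O[Si](CC)(CC)CC)C[C@H](O[Si](CC)(CC)CC)C[C@H](O[Si](CC)(CC)CC)C[C@H](O[Si](CC)(CC)CC)CCO[Si](CC)(CC)CC | intermediate (not isolated)
30 | (E)-C15 vinyl iodide, C14 methyl, heptakis-TES | I/C=C(\C)[C@H](O[Si](CC)(CC)CC)[C@@H](O[Si](CC)(CC)CC)[C@@H](O[Si](CC)(CC)CC)C[C@H](O[Si](CC)(CC)CC)C[C@H](O[Si](CC)(CC)CC)C[C@H](O[Si](CC)(CC)CC)CCO[Si](CC)(CC)CC | intermediate
31 | C3 alkoxydimethylsulfonium chloride | I/C=C(\C)[C@H](O[Si](CC)(CC)CC)[C@@H](O[Si](CC)(CC)CC)[C@@H](O[Si](CC)(CC)CC)C[C@H](O[Si](CC)(CC)CC)C[C@H](O[Si](CC)(CC)CC)C[C@H](O[Si](CC)(CC)CC)CCO[S+](C)C.[Cl-] | intermediate (not isolated)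
32 | C3 aldehyde, hexakis-TES (O5–O13), C15 vinyl iodide | I/C=C(\C)[C@H](O[Si](CC)(CC)CC)[C@@H](O[Si](CC)(CC)CC)[C@@H](O[Si](CC)(CC)CC)C[C@H](O[Si](CC)(CC)CC)C[C@H](O[Si](CC)(CC)CC)C[C@H](O[Si](CC)(CC)CC)CC=O | intermediate
33 | methyl 3-oxooctanoate | CCCCCC(=O)CC(=O)OC | starting material
34 | methyl (S)-3-hydroxyoctanoate | CCCCC[C@H](O)CC(=O)OC | intermediate
35 | (S)-3-hydroxyoctanoic acid | CCCCC[C@H](O)CC(=O)O | intermediate
36 | (2S,6S)-2-tert-butyl-6-pentyl-1,3-dioxan-4-one (cis) | CCCCC[C@H]1CC(=O)O[C@@H](C(C)(C)C)O1 | intermediate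
37 | lithium enolate of 36 | CCCCC[C@H]1C=C(O[Li])O[C@@H](C(C)(C)C)O1 | intermediate (not isolated)
38 | aldol adduct: 5-substituted dioxanone, 5,6-trans, (3R)-carbinol, 2,3-anti | CCCCC[C@@H]1O[C@H](C(C)(C)C)OC(=O)[C@H]1[C@H](O)C[C@@H](O[Si](CC)(CC)CC)C[C@@H](O[Si](CC)(CC)CC)C[C@@H](O[Si](CC)(CC)CC)C[C@H](O[Si](CC)(CC)CC)[C@H](O[Si](CC)(CC)CC)[C@@H](O[Si](CC)(CC)CC)/C(C)=C/I | intermediate
39 | 1',3-dihydroxy C1 acid (C1–C15 with side chain) | CCCCC[C@H](O)[C@@H](C(=O)O)[C@H](O)C[C@@H](O[Si](CC)(CC)CC)C[C@@H](O[Si](CC)(CC)CC)C[C@@H](O[Si](CC)(CC)CC)C[C@H](O[Si](CC)(CC)CC)[C@H](O[Si](CC)(CC)CC)[C@@H](O[Si](CC)(CC)CC)/C(C)=C/I | intermediate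
40 | triethylsilyl ester of 41 | CCCCC[C@H](O[Si](CC)(CC)CC)[C@@H](C(=O)O[Si](CC)(CC)CC)[C@H](O[Si](CC)(CC)CC)C[C@@H](O[Si](CC)(CC)CC)C[C@@H](O[Si](CC)(CC)CC)C[C@@H](O[Si](CC)(CC)CC)C[C@H](O[Si](CC)(CC)CC)[C@H](O[Si](CC)(CC)CC)[C@@H](O[Si](CC)(CC)CC)/C(C)=C/I | intermediate (not isolated)
41 | octakis-TES C1 acid (O1', O3, O5, O7, O9, O11, O12, O13) with C15 vinyl iodide | CCCCC[C@H](O[Si](CC)(CC)CC)[C@@H](C(=O)O)[C@H](O[Si](CC)(CC)CC)C[C@@H](O[Si](CC)(CC)CC)C[C@@H](O[Si](CC)(CC)CC)C[C@@H](O[Si](CC)(CC)CC)C[C@H](O[Si](CC)(CC)CC)[C@H](O[Si](CC)(CC)CC)[C@@H](O[Si](CC)(CC)CC)/C(C)=C/I | intermediate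
42 | 3,4-di-O-acetyl-L-fucal | C[C@@H]1OC=C[C@H](OC(C)=O)[C@@H]1OC(C)=O | starting material
43 | (2E,4S,5S)-4-acetoxy-5-hydroxyhex-2-enal | C[C@H](O)[C@@H](OC(C)=O)/C=C/C=O | intermediate
44 | (2E,4S,5S)-4-acetoxy-5-(triethylsilyloxy)hex-2-enal | C[C@H](O[Si](CC)(CC)CC)[C@@H](OC(C)=O)/C=C/C=O | intermediate
45 | (2E,4E,6S,7S)-6-acetoxy-7-(triethylsilyloxy)octa-2,4-dienal | C[C@H](O[Si](CC)(CC)CC)[C@@H](OC(C)=O)/C=C/C=C/C=O | intermediate
46 | (2S,3S,4E,6E,8E)-9-iodo-2-(triethylsilyloxy)nona-4,6,8-trien-3-yl acetate | C[C@H](O[Si](CC)(CC)CC)[C@@H](OC(C)=O)/C=C/C=C/C=C/I | intermediate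
47 | (2S,3S,4E,6E,8E)-9-iodo-2-(triethylsilyloxy)nona-4,6,8-trien-3-ol | C[C@H](O[Si](CC)(CC)CC)[C@@H](O)/C=C/C=C/C=C/I | intermediate
48 | (2S,3S,4E,6E,8E)-3-(tert-butyldimethylsilyloxy)-9-iodo-2-(triethylsilyloxy)nona-4,6,8-triene | C[C@H](O[Si](CC)(CC)CC)[C@@H](O[Si](C)(C)C(C)(C)C)/C=C/C=C/C=C/I | intermediate
49 | (2S,3S,4E,6E,8E)-3-(tert-butyldimethylsilyloxy)-9-iodonona-4,6,8-trien-2-ol | C[C@H](O)[C@@H](O[Si](C)(C)C(C)(C)C)/C=C/C=C/C=C/I | intermediate
50 | (E)-1,2-bis(tributylstannyl)ethene | CCCC[Sn](CCCC)(CCCC)/C=C/[Sn](CCCC)(CCCC)CCCC | starting material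
51 | (2S,3S,4E,6E,8E,10E)-3-(tert-butyldimethylsilyloxy)-11-(tributylstannyl)undeca-4,6,8,10-tetraen-2-ol | C[C@H](O)[C@@H](O[Si](C)(C)C(C)(C)C)/C=C/C=C/C=C/C=C/[Sn](CCCC)(CCCC)CCCC | intermediate
52 | mixed 2,4,6-trichlorobenzoic anhydride of 41 | CCCCC[C@H](O[Si](CC)(CC)CC)[C@@H](C(=O)OC(=O)c1c(Cl)cc(Cl)cc1Cl)[C@H](O[Si](CC)(CC)CC)C[C@@H](O[Si](CC)(CC)CC)C[C@@H](O[Si](CC)(CC)CC)C[C@@H](O[Si](CC)(CC)CC)C[C@H](O[Si](CC)(CC)CC)[C@H](O[Si](CC)(CC)CC)[C@@H](O[Si](CC)(CC)CC)/C(C)=C/I | intermediate (not isolated)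
53 | seco ester: C1 acid 41 esterified at O25 of 51 (C15 iodide, C16 stannane) | CCCCC[C@H](O[Si](CC)(CC)CC)[C@@H](C(=O)O[C@@H](C)[C@@H](O[Si](C)(C)C(C)(C)C)/C=C/C=C/C=C/C=C/[Sn](CCCC)(CCCC)CCCC)[C@H](O[Si](CC)(CC)CC)C[C@@H](O[Si](CC)(CC)CC)C[C@@H](O[Si](CC)(CC)CC)C[C@@H](O[Si](CC)(CC)CC)C[C@H](O[Si](CC)(CC)CC)[C@H](O[Si](CC)(CC)CC)[C@@H](O[Si](CC)(CC)CC)/C(C)=C/I | intermediate
54 | nonasilyl macrolide (eight TES ethers, O24 TBS) | CCCCC[C@H](O[Si](CC)(CC)CC)[C@H]1C(=O)O[C@@H](C)[C@@H](O[Si](C)(C)C(C)(C)C)/C=C/C=C/C=C/C=C/C=C(\C)[C@H](O[Si](CC)(CC)CC)[C@@H](O[Si](CC)(CC)CC)[C@@H](O[Si](CC)(CC)CC)C[C@H](O[Si](CC)(CC)CC)C[C@H](O[Si](CC)(CC)CC)C[C@H](O[Si](CC)(CC)CC)C[C@H]1O[Si](CC)(CC)CC | intermediate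
55 | CNP0296784.1, (2R,3R,5S,7R,9R,11S,12S,13S,14E,16E,18E,20E,22E,24S,25S)-3,5,7,9,11,12,13,24-octahydroxy-2-[(1S)-1-hydroxyhexyl]-14-methylhexacosa-14,16,18,20,22-pentaen-25-olide | CCCCC[C@H](O)[C@H]1C(=O)O[C@@H](C)[C@@H](O)/C=C/C=C/C=C/C=C/C=C(\C)[C@H](O)[C@@H](O)[C@@H](O)C[C@H](O)C[C@H](O)C[C@H](O)C[C@H]1O | target

**Count.** Total: 37 steps. Longest linear sequence: 21 steps (6–20, 24–26, 35–37).

**Steps most likely to fail**

Step 24 (aldol). The closed transition state may discriminate the two aldehyde faces poorly, which erodes the C3 configuration, and the dioxanone enolate may undergo β-elimination if the temperature rises. The fallback replaces stereoselective C–C bond formation by oxidation and reagent-controlled reduction. The aldol is run from 32 and 36 as before, and the crude mixture of 38 and its C3 epimer, the (3S)-aldol F1, is oxidised with Dess–Martin periodinane (NaHCO3, CH2Cl2) to the β-keto lactone F2, in which the trans arrangement at C2 is the thermodynamically preferred one. CBS reduction with catecholborane and (S)-2-methyl-CBS-oxazaborolidine (toluene, −78 °C), the ring-bearing branch acting as the large ketone substituent, should return 38.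

Step 13 (relay coupling). The silyl shift may occur before the second epoxide is present, or the relay anion may be quenched by proton transfer, so that mono-alkylated or symmetrically bis-alkylated material forms. The fallback makes the same two bonds stepwise by Corey–Seebach alkylation. It sets out from 7: 2-lithio-1,3-dithiane (1,3-dithiane, n-BuLi, THF, −30 °C) opens the epoxide at C8 to give the hydroxy dithiane F3, silylation (TBSCl, imidazole, DMF) gives the tris-silyl ether F4, and a second lithiation (t-BuLi, THF/HMPA, −78 °C) followed by 17 gives 22.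

Step 35 (esterification). Acyl transfer to the hindered C25 hydroxyl may be slow, and the activated acid may then lose its C2 configuration through ketene formation or eliminate the C3 silyloxy group. The fallback reverses the order of the two ring-forming bonds. Intermolecular Stille coupling of acid 41 with stannane 51 (Pd2(dba)3, AsPh3, iPr2NEt, DMF, rt) gives the pentaene seco acid F5, and Shiina macrolactonisation (2-methyl-6-nitrobenzoic anhydride, DMAP, toluene, high dilution, rt) gives 54, so that steps 35 and 36 are both replaced.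

Further compounds
F1 | step 24 | (3S)-epimer of aldol adduct 38 | CCCCC[C@@H]1O[C@H](C(C)(C)C)OC(=O)[C@H]1[C@@H](O)C[C@@H](O[Si](CC)(CC)CC)C[C@@H](O[Si](CC)(CC)CC)C[C@@H](O[Si](CC)(CC)CC)C[C@H](O[Si](CC)(CC)CC)[C@H](O[Si](CC)(CC)CC)[C@@H](O[Si](CC)(CC)CC)/C(C)=C/I
F2 | step 24 | C3 ketone (5-acyl-1,3-dioxan-4-one, 5,6-trans) | CCCCC[C@@H]1O[C@H](C(C)(C)C)OC(=O)[C@H]1C(=O)C[C@@H](O[Si](CC)(CC)CC)C[C@@H](O[Si](CC)(CC)CC)C[C@@H](O[Si](CC)(CC)CC)C[C@H](O[Si](CC)(CC)CC)[C@H](O[Si](CC)(CC)CC)[C@@H](O[Si](CC)(CC)CC)/C(C)=C/I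
F3 | step 13 | 2-[(2R,4R)-4,6-bis(tert-butyldimethylsilyloxy)-2-hydroxyhexyl]-1,3-dithiane (C3–C9, free 7-OH) | O[C@@H](CC1SCCCS1)C[C@H](O[Si](C)(C)C(C)(C)C)CCO[Si](C)(C)C(C)(C)C
F4 | step 13 | 2-[2,4,6-tris(tert-butyldimethylsilyloxy)hexyl]-1,3-dithiane (C3–C9, O7 TBS) | S1CCCSC1C[C@H](O[Si](C)(C)C(C)(C)C)C[C@H](O[Si](C)(C)C(C)(C)C)CCO[Si](C)(C)C(C)(C)C
F5 | step 35 | pentaene seco acid (C1 acid, free 25-OH, O24 TBS, eight TES ethers) | CCCCC[C@H](O[Si](CC)(CC)CC)[C@@H](C(=O)O)[C@H](O[Si](CC)(CC)CC)C[C@@H](O[Si](CC)(CC)CC)C[C@@H](O[Si](CC)(CC)CC)C[C@@H](O[Si](CC)(CC)CC)C[C@H](O[Si](CC)(CC)CC)[C@H](O[Si](CC)(CC)CC)[C@@H](O[Si](CC)(CC)CC)/C(C)=C/C=C/C=C/C=C/C=C/[C@H](O[Si](C)(C)C(C)(C)C)[C@H](C)O
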